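The two outer diarylmethane bonds are disconnected. In each arm the terminal CH2 is attached to C5 of the inner 2-hydroxybenzyl ring, the carbon para to that ring's phenolic OH (on C2), which is where a phenol naturally captures an o-quinone methide. One operation therefore joins two 3,5-dibromo-o-quinone methides to both arm rings of (2S)-6,8-bis(3-bromo-2-hydroxybenzyl)-5-hydroxy-7-methoxyflavanone, a pinostrobin with ring A fully substituted whose arm rings carry bromine at the competing ortho carbon (C3) and are open only at C5. The C2 stereocentre comes from (2S)-pinostrobin and is never touched; one hydrogenolysis finally removes all six bromines.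

Key step: step 4

Assumption: the target is taken as drawn in its SMILES (7-OMe, both arms extended, 2S) and commercial (2S)-pinostrobin is taken to be enantiopure (to be confirmed by chiral HPLC); all phenols stay unprotected, because the arm OH groups activate the key step and the 5-OH is held in its hydrogen bond to C4=O.

Step 1
Reactants: 1 3-bromo-2-hydroxybenzaldehyde
Product: 2 3-bromo-2-hydroxybenzyl alcohol
Conditions: NaBH4 (1 equiv), MeOH–THF, 0 °C → rt; sat. aq. NH4Cl quench (pH about 6, no heating)
Reagents that add atoms: none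
Why: Borohydride reduction of an aryl aldehyde to the benzylic alcohol is chemoselective and leaves the aryl bromide and the phenol untouched, and the near-neutral work-up avoids premature condensation of the product through its free para carbon.

Step 2
Reactants: 3 (2S)-pinostrobin [(2S)-5-hydroxy-7-methoxyflavanone]; 2 3-bromo-2-hydroxybenzyl alcohol
Product: 7 (2S)-6,8-bis(3-bromo-2-hydroxybenzyl)-5-hydroxy-7-methoxyflavanone, via bromo-o-quinone methide 4 (not isolated), via 6-monobenzyl flavanone 5 (not isolated), via 8-monobenzyl flavanone 6 (not isolated)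
Conditions: anhydrous ZnCl2 (3 equiv), dry 1,4-dioxane, 80 °C; 2 (3 equiv) added in portions
Reagents that add atoms: none
Why: In this Lewis-acid-mediated o-quinone methide C-benzylation (Friedel–Crafts type, established for 5-hydroxyflavanones with 2-hydroxybenzyl alcohol), ZnCl2 dehydrates 2 to 4, which is captured at C6 and C8, the only free carbons of the phloroglucinol-type ring A; this ring is far more nucleophilic than the bromine-deactivated para carbon of the reagent or of the installed arms, so reaction should stop at 7, and no stereocentre is formed while C2, whose unsubstituted phenyl offers no quinone methide path for ring opening, should stay S.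

Step 3
Reactants: 8 3,5-dibromo-2-hydroxybenzaldehyde
Product: 9 3,5-dibromo-2-hydroxybenzyl alcohol
Conditions: NaBH4 (1 equiv), MeOH–THF, 0 °C → rt; sat. aq. NH4Cl quench
Reagents that add atoms: none
Why: The same chemoselective borohydride reduction of an aryl aldehyde applies, and with both ortho and the para carbon blocked the product cannot self-condense through carbon.

Step 4
Reactants: 7 (2S)-6,8-bis(3-bromo-2-hydroxybenzyl)-5-hydroxy-7-methoxyflavanone; 9 3,5-dibromo-2-hydroxybenzyl alcohol
Product: 13 (2S)-6,8-bis[3-bromo-5-(3,5-dibromo-2-hydroxybenzyl)-2-hydroxybenzyl]-5-hydroxy-7-methoxyflavanone, via dibromo-o-quinone methide 10 (not isolated), via C6-arm-extended flavanone 11 (not isolated), via C8-arm-extended flavanone 12 (not isolated)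
Conditions: TsOH·H2O (0.2 equiv), HFIP–CH2Cl2 (3:1), 40 °C; 9 (3 equiv) added in portions
Reagents that add atoms: none
Why: Acid-assisted loss of water from 9 in the ionising, non-nucleophilic medium gives the electron-poor o-quinone methide 10, which each arm ring of 7 captures through the carbon para to its phenolic OH in a Friedel–Crafts-type conjugate addition; proton loss restores both phenols, and the second arm reacts in the same way through 11 or 12. The closest known reaction type is the acid-catalysed condensation of bromine-blocked 2-hydroxybenzyl alcohols with phenols used in stepwise phenol–formaldehyde oligomer synthesis, together with the o-quinone methide C-benzylation of flavanones. No ring is closed and no stereocentre is created. The step needs exclusive attack at C5 of each arm ring, and the substrate secures it: arm C3 (ortho to OH) carries bromine, ring A is hexasubstituted, the C2-phenyl is unactivated, and every ortho and para carbon of the incoming ring is brominated, so neither chain growth nor carbon self-condensation of the reagent is possible, while O-alkylated adducts can revert to 10 under the acid. Catalytic sulfonic acid at 40 °C should be too mild for retro-oxa-Michael opening of the hydrogen-bonded flavanone, so C2 should remain S.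

Step 5
Reactants: 13 (2S)-6,8-bis[3-bromo-5-(3,5-dibromo-2-hydroxybenzyl)-2-hydroxybenzyl]-5-hydroxy-7-methoxyflavanone
Product: 14 5''-(2''''-hydroxybenzyl)uvarinol as drawn, (2S)-5-hydroxy-6,8-bis[2-hydroxy-5-(2-hydroxybenzyl)benzyl]-7-methoxyflavanone
Conditions: H2 (1 atm), 10% Pd/C, NaOAc (8 equiv), EtOAc–MeOH (1:1), rt; stopped when debromination is complete
Reagents that add atoms: none
Why: Heterogeneous palladium-catalysed hydrogenolysis (hydrodebromination) of aryl C–Br bonds is fast at 1 atm once the HBr is buffered, whereas the hydrogen-bonded C4 ketone and the C2–O1 benzylic ether of a flavanone are reduced far more slowly, so all six bromines should be exchanged for hydrogen with C2 unaffected.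

Compound list
1 | 3-bromo-2-hydroxybenzaldehyde | O=Cc1cccc(Br)c1O | starting material
2 | 3-bromo-2-hydroxybenzyl alcohol | OCc1cccc(Br)c1O | intermediate
3 | (2S)-pinostrobin, (2S)-5-hydroxy-7-methoxyflavanone | COc1cc(O)c2c(c1)O[C@H](c1ccccc1)CC2=O | starting material
4 | 2-bromo-6-methylidenecyclohexa-2,4-dien-1-one (bromo-o-quinone methide) | C=C1C=CC=C(Br)C1=O | intermediate
5 | (2S)-6-(3-bromo-2-hydroxybenzyl)-5-hydroxy-7-methoxyflavanone | COc1c(Cc2cccc(Br)c2O)c(O)c2c(c1)O[C@H](c1ccccc1)CC2=O | intermediate
6 | (2S)-8-(3-bromo-2-hydroxybenzyl)-5-hydroxy-7-methoxyflavanone | COc1cc(O)c2c(c1Cc1cccc(Br)c1O)O[C@H](c1ccccc1)CC2=O | intermediate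
7 | (2S)-6,8-bis(3-bromo-2-hydroxybenzyl)-5-hydroxy-7-methoxyflavanone | COc1c(Cc2cccc(Br)c2O)c(O)c2c(c1Cc1cccc(Br)c1O)O[C@H](c1ccccc1)CC2=O | intermediate
8 | 3,5-dibromo-2-hydroxybenzaldehyde | O=Cc1cc(Br)cc(Br)c1O | starting material
9 | 3,5-dibromo-2-hydroxybenzyl alcohol | OCc1cc(Br)cc(Br)c1O | intermediate
10 | 2,4-dibromo-6-methylidenecyclohexa-2,4-dien-1-one (dibromo-o-quinone methide) | C=C1C=C(Br)C=C(Br)C1=O | intermediate
11 | (2S)-6-[3-bromo-5-(3,5-dibromo-2-hydroxybenzyl)-2-hydroxybenzyl]-8-(3-bromo-2-hydroxybenzyl)-5-hydroxy-7-methoxyflavanone | COc1c(Cc2cc(Cc3cc(Br)cc(Br)c3O)cc(Br)c2O)c(O)c2c(c1Cc1cccc(Br)c1O)O[C@H](c1ccccc1)CC2=O | intermediate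
12 | (2S)-8-[3-bromo-5-(3,5-dibromo-2-hydroxybenzyl)-2-hydroxybenzyl]-6-(3-bromo-2-hydroxybenzyl)-5-hydroxy-7-methoxyflavanone | COc1c(Cc2cccc(Br)c2O)c(O)c2c(c1Cc1cc(Cc3cc(Br)cc(Br)c3O)cc(Br)c1O)O[C@H](c1ccccc1)CC2=O | intermediate
13 | (2S)-6,8-bis[3-bromo-5-(3,5-dibromo-2-hydroxybenzyl)-2-hydroxybenzyl]-5-hydroxy-7-methoxyflavanone | COc1c(Cc2cc(Cc3cc(Br)cc(Br)c3O)cc(Br)c2O)c(O)c2c(c1Cc1cc(Cc3cc(Br)cc(Br)c3O)cc(Br)c1O)O[C@H](c1ccccc1)CC2=O | intermediate
14 | 5''-(2''''-hydroxybenzyl)uvarinol as drawn, (2S)-5-hydroxy-6,8-bis[2-hydroxy-5-(2-hydroxybenzyl)benzyl]-7-methoxyflavanone | COc1c(Cc2cc(Cc3ccccc3O)ccc2O)c(O)c2c(c1Cc1cc(Cc3ccccc3O)ccc1O)O[C@H](c1ccccc1)CC2=O | target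

Total step count: 5. Longest linear sequence: 4 steps (1 → 2 → 7 → 13 → 14).

Steps most likely to fail

Step 4. The para carbons of the bromine-deactivated arm phenols may add too slowly, so that the quinone methide is consumed by self-trimerisation and O-alkylation and the reaction stalls after one arm; prolonged acid exposure could also erode the configuration at C2. The fallback sets out from 9 (with 3) and returns to the route at 13, making the difficult aryl–CH2 bond on simple achiral phenols. Compound 9 would be condensed with a large excess of 2-bromophenol (cat. conc. HCl, AcOH, 60 °C; para attack expected to dominate, product purified by crystallisation) to give 2-bromo-4-(3,5-dibromo-2-hydroxybenzyl)phenol F1. Hydroxymethylation of F1 at its single free ortho carbon (aq. CH2O, NaOH, rt, Lederer–Manasse reaction, neutralised with AcOH) would give 3-bromo-5-(3,5-dibromo-2-hydroxybenzyl)-2-hydroxybenzyl alcohol F2, a reagent with every ortho and para carbon blocked. F2 would then replace 2 in the ZnCl2/dioxane benzylation of 3, where the highly nucleophilic ring A is the acceptor, to give 13 directly; step 5 follows unchanged and 7 is bypassed.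

Step 2. The unblocked para carbon of the reagent and of the newly installed arms may compete with ring A, leading to over-benzylation and reagent oligomerisation, or the second, more hindered benzylation may not go to completion. The fallback sets out from 3 and returns to the route at 14, using orthogonal halogens so that the reagent is fully blocked. Commercially available 5-bromo-3-chloro-2-hydroxybenzaldehyde would be reduced with NaBH4 to 5-bromo-3-chloro-2-hydroxybenzyl alcohol F3. ZnCl2/dioxane benzylation of 3 with excess F3 should give (2S)-6,8-bis(5-bromo-3-chloro-2-hydroxybenzyl)-5-hydroxy-7-methoxyflavanone F4 without chain growth. Chemoselective hydrogenolysis of the two para C–Br bonds (H2 1 atm, Pd/C, NaOAc, EtOAc, rt, stopped after two equivalents; aryl bromide reacts far faster than aryl chloride) would unmask the para carbons and give (2S)-6,8-bis(3-chloro-2-hydroxybenzyl)-5-hydroxy-7-methoxyflavanone F5. The conditions of step 4 with 9 would give (2S)-6,8-bis[3-chloro-5-(3,5-dibromo-2-hydroxybenzyl)-2-hydroxybenzyl]-5-hydroxy-7-methoxyflavanone F6, and exhaustive hydrodehalogenation (H2 3 atm, Pd/C, NaOAc, MeOH, 40 °C) would return to the route at 14.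

Step 5. Hydrogen on palladium may over-reduce the flavanone (cleavage of the benzylic C2–O1 bond or reduction of C4=O), or bromide may poison the catalyst and leave debromination incomplete. The fallback sets out from 13 and returns to the route at 14 by a radical-chain hydrodebromination that involves neither H2 nor a metal surface: Bu3SnH (excess), AIBN, toluene, 90 °C, followed by KF work-up to remove tin residues. No new compound is made.

Further compounds
F1 | step 4 | 2-bromo-4-(3,5-dibromo-2-hydroxybenzyl)phenol | Oc1ccc(Cc2cc(Br)cc(Br)c2O)cc1Br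
F2 | step 4 | 3-bromo-5-(3,5-dibromo-2-hydroxybenzyl)-2-hydroxybenzyl alcohol | OCc1cc(Cc2cc(Br)cc(Br)c2O)cc(Br)c1O
F3 | step 2 | 5-bromo-3-chloro-2-hydroxybenzyl alcohol | OCc1cc(Br)cc(Cl)c1O
F4 | step 2 | (2S)-6,8-bis(5-bromo-3-chloro-2-hydroxybenzyl)-5-hydroxy-7-methoxyflavanone | COc1c(Cc2cc(Br)cc(Cl)c2O)c(O)c2c(c1Cc1cc(Br)cc(Cl)c1O)O[C@H](c1ccccc1)CC2=O
F5 | step 2 | (2S)-6,8-bis(3-chloro-2-hydroxybenzyl)-5-hydroxy-7-methoxyflavanone | COc1c(Cc2cccc(Cl)c2O)c(O)c2c(c1Cc1cccc(Cl)c1O)O[C@H](c1ccccc1)CC2=O
F6 | step 2 | (2S)-6,8-bis[3-chloro-5-(3,5-dibromo-2-hydroxybenzyl)-2-hydroxybenzyl]-5-hydroxy-7-methoxyflavanone | COc1c(Cc2cc(Cc3cc(Br)cc(Br)c3O)cc(Cl)c2O)c(O)c2c(c1Cc1cc(Cc3cc(Br)cc(Br)c3O)cc(Cl)c1O)O[C@H](c1ccccc1)CC2=O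
F0 | step 5 | none | none
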